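G, the product, forms beyond X in this chain, but the question here is how much of the intermediate X stands at the end.

    G → J (k1 = 6.7 × 10⁻⁴ h⁻¹)
    X → L (k2 = 0.29 h⁻¹)
    E → X (k3 = 4.8 h⁻¹)
    Q ⇌ G (K4 = 3.1, k4 = 0.043 h⁻¹)
    L → Q (k5 = 0.072 h⁻¹)

in all of them: E 15 mM
- summer: one stirred flow tank at steady state, fed with the mixture as stated, mean residence time 12 h
- spring: plug flow through a tube for 12 h, no back-mixing; time 12 h
- autumn: everything together in a closed stirred flask, run for 12 h; time 12 h

- the set-up with the highest amount of X at the outlet or at the end, in percent of the E put in ("none" if the first two lie within 2 percentage points) (summer / spring / autumn / none)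
- amount of X at the outlet or at the end, in percent of the E put in, summer
- amount of X at the outlet or at the end, in percent of the E put in, spring
- amount of X at the outlet or at the end, in percent of the E put in, autumn

I count turnovers. E → X runs faster than X → L, which makes X → L the rate-limiting step of this pair, and X is lost with a half-life of 2.4 h, shorter than the time. My quantity is the turnover count of X, the rate constant of X → L times the time X is given: 3.48.

The first setting is the vessel. Every parcel in the tube and the closed flask has the same age, so these two share one line, with a small correction 1.06 for the time E takes to react:

c_X / c_E,charged = 1.06 · exp(−3.48) = 3.28% in the tube, 3.28% in the closed flask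

The stirred tank holds parcels of every age, and its balance gives a fraction 0.983 of E converted:

c_X / c_E,charged = 0.983 / (1 + 3.48) = 21.9%

At this count the exponential is smaller than the tank's fraction, so I commit to summer.

The second setting is the time. It enters through the count, so a tube read earlier, but well after E has reacted, should hold more X.

The forecast also names summer, with 21.9% (21.5% to 22.4%) for summer and 3.3% (3.2% to 3.4%) for both spring and autumn. Its ground is “E turns to X almost at once, so X is set by its slower decay”.

The simulation gives summer, with 21.9%, 3.28% and 3.28% for summer, spring and autumn. In the tube at 6.00 h, after 1.74 turnovers, E stands at 0%, X at 18.7% and L at 62.8%. In the tube at 12.0 h L → Q is running on 52.6% of L, which is being made at 0.252 of the rate it is used, and Q holds 35.9%.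

For the same tube read at 3.0 h, the count is 0.870, which gives 44.4% X. The simulation gives 44.6%.

The numbers of this flask belong to no real substance; the run is a simulation.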